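**Plan**

- Cuts, in retrosynthetic order: C11–C12 (α-sulfonyl carbanion + allylic bromide from farnesol); the C3 carbinol (ketone reduction); the C4–C5 bond of ring A, unmade as a semipinacol shift back to a cis-fused cyclopentanol (ring C3–C2–C1–C10–C5, no C4) with an isopropenyl group on C3; then isopropenyl–C3, C8–CH3, the lactone C11–O/CO2, and finally C5–C6 and C9–C10 (Diels–Alder).
- Forward order: ring B is annulated onto a five-membered precursor of ring A by a catalytic asymmetric Diels–Alder reaction; ring A reaches its final size only in step 14; the chain is joined last.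
- Enabling feature: ring A holds the array C3(O)–C4(CH3)2–C5(H), with C5–H cis to the C10 methyl. This is what results when the ring-fusion carbon C5 of a cis-hydrindanol migrates with retention from C3 to an exocyclic Me2C cation equivalent. The cis fusion is the stable one for the hydrindan-1-one, so C5 is set in the small ring and then frozen.
- Stereochemistry: C10 from the chiral copper catalyst; C9 by an epimerisation–lactonisation funnel onto the C5 ester (activating group, then temporary ring, finally lost as CO2); C8 by equatorial methyl addition to the lactone-locked ketone; C5 by thermodynamic cis fusion and retentive migration; C3 by CBS reagent control; E-alkenes from farnesol and SeO2.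

Key step: step 14

**Remarks**

- The SMILES is taken as written: C5–H is on the same face as the C10 methyl (cis-fused decalin), which with the 3-hydroxyl present is (3S,5S,8R,9R,10S), all-E.
- Locants are those of the target (ring A: C1–C5, C10; ring B: C5–C10; C11 on C9; β = face of the C10 methyl).
- C9 of 8 and 9 is drawn with C11 cis to the C10 methyl; the other epimer serves equally because step 8 equilibrates C9. The carbinol centres at C3 in 9–12 and 17 are drawn as one epimer, and C5 of 5, C9 of 10 and C11 of 27/28 are left open; all are removed or equilibrated later.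
- The (S,S)-ligand of step 6 is assumed to give the 10S series; if the sense is opposite, its mirror image is used.

**Route**

Step 1
Reactants: 1 3-methylcyclopent-2-en-1-one
Product: 2 2-iodo-3-methylcyclopent-2-en-1-one
Conditions: I2, pyridine, CH2Cl2, rt
Reagents that add atoms: iodine, [I][I]
Why: Pyridine-mediated α-iodination of a cyclic enone (conjugate addition of pyridine, iodination of the enolate, elimination; a Baylis–Hillman-type sequence) puts a coupling handle on the α-carbon, the future C5.

Step 2
Reactants: 2 2-iodo-3-methylcyclopent-2-en-1-one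
Product: 3 methyl 2-methyl-5-oxocyclopent-1-ene-1-carboxylate
Conditions: PdCl2(PPh3)2 (5 mol %), CO (1 atm), MeOH, Et3N, DMF, 60 °C
Reagents that add atoms: carbon monoxide, [C-]#[O+]; methanol, CO
Why: Palladium-catalysed alkoxycarbonylation of the vinyl iodide (oxidative addition to zerovalent palladium, CO insertion, methanolysis) should give the alkylidene β-keto ester whose two carbonyl groups on C5 activate C5=C10 and allow two-point binding to a Lewis acid.

Step 3
Reactants: 4 3-[(tert-butyldimethylsilyl)oxy]propanal
Product: 5 racemic 5-[(tert-butyldimethylsilyl)oxy]pent-1-en-3-ol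
Conditions: CH2=CHMgBr, THF, −78 °C → 0 °C; aq NH4Cl
Reagents that add atoms: vinylmagnesium bromide, C=C[Mg]Br
Why: Grignard addition to the aldehyde; the carbinol centre is of no consequence because it is oxidised in step 4.

Step 4
Reactants: 5 racemic 5-[(tert-butyldimethylsilyl)oxy]pent-1-en-3-ol
Product: 6 5-[(tert-butyldimethylsilyl)oxy]pent-1-en-3-one
Conditions: Dess–Martin periodinane, NaHCO3, CH2Cl2, 0 °C
Reagents that add atoms: none
Why: Dess–Martin oxidation of the allylic alcohol under buffered, non-basic conditions should give the vinyl ketone without β-elimination of the silyloxy group.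

Step 5
Reactants: 6 5-[(tert-butyldimethylsilyl)oxy]pent-1-en-3-one
Product: 7 (3Z)-3,5-bis[(tert-butyldimethylsilyl)oxy]penta-1,3-diene
Conditions: TBSOTf, Et3N, CH2Cl2, −78 °C → 0 °C
Reagents that add atoms: tert-butyldimethylsilyl triflate, CC(C)(C)[Si](C)(C)OS(=O)(=O)C(F)(F)F
Why: Soft enolisation (silyl triflate/amine) on the only enolisable side gives the 2-silyloxy diene as the Z enol ether, which places the CH2OTBS group (future C11) on the outside of the s-cis diene.

Step 6
Reactants: 3 methyl 2-methyl-5-oxocyclopent-1-ene-1-carboxylate; 7 (3Z)-3,5-bis[(tert-butyldimethylsilyl)oxy]penta-1,3-diene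
Product: 8 cis-fused Diels–Alder adduct (3-oxo; 5β-CO2Me; 10β-CH3; 9β-CH2OTBS; C7=C8 enol ether with 8-OTBS)
Conditions: Cu(SbF6)2 (divalent copper) with (S,S)-2,2′-isopropylidenebis(4-tert-butyl-2-oxazoline), 10 mol %, 4 Å MS, CH2Cl2, −40 °C → rt
Reagents that add atoms: none
Why: Lewis-acid-catalysed Diels–Alder reaction of a chelating alkylidene β-keto ester: the enol-ether carbon C9 bonds to the enone β-carbon C10 and C6 to C5 (para orientation of a 2-silyloxy diene), suprafacial addition makes the ring fusion cis with the ester and the C10 methyl on one face, and the C2-symmetric copper–bis(oxazoline) chelate of the two carbonyls exposes one face of the dienophile, which sets C10.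

Step 7
Reactants: 8 cis-fused Diels–Alder adduct
Product: 9 3α-alcohol of the adduct (ester and both silyl groups retained)
Conditions: NaBH4, MeOH–CH2Cl2, −40 °C
Reagents that add atoms: none
Why: Borohydride reduction of the only free ketone (C3) masks it as an alcohol, so that C8, still a silyl enol ether, becomes the only ketone in step 8; the new carbinol centre is erased in step 10.

Step 8
Reactants: 9 3α-alcohol of the adduct
Product: 11 bridged δ-lactone (C11–O–CO–C5; 8-oxo; 3α-hydroxy), via hydroxy keto ester 10 (not isolated)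
Conditions: TBAF, THF, 0 °C → 40 °C; aq NH4Cl
Reagents that add atoms: none
Why: Fluoride desilylation frees the C8 ketone and the C11 alkoxide, C9 epimerises through the C8 enolate, and only the epimer with C11 cis to the C5 ester can close the six-membered lactone (intramolecular transesterification), so both C9 epimers should drain into one bridged lactone in which C9 is a non-enolisable bridgehead.

Step 9
Reactants: 11 bridged δ-lactone
Product: 12 lactone diol (8α-hydroxy-8β-methyl; 3α-hydroxy)
Conditions: MeMgBr (excess), CeCl3, THF, −78 °C; aq NH4Cl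
Reagents that add atoms: methylmagnesium bromide, C[Mg]Br
Why: Cerium-mediated Grignard addition: the lactone bridge holds ring B in the chair in which C1 of ring A is axial and syn to the α-face of C8 (the situation of 3,3,5-trimethylcyclohexanone), so the methyl group should enter equatorially from the β-face and leave the 8α-hydroxyl, while the hindered lactone is not attacked.

Step 10
Reactants: 12 lactone diol
Product: 13 β-keto lactone (3-oxo; 8α-hydroxy-8β-methyl)
Conditions: Dess–Martin periodinane, NaHCO3, CH2Cl2, rt
Reagents that add atoms: none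
Why: Dess–Martin oxidation returns C3 to the ketone (the tertiary C8 alcohol is inert), which makes the lactone carbonyl on C5 part of a β-keto ester ready for decarboxylation.

Step 11
Reactants: 13 β-keto lactone
Product: 15 cis-hydrindanone sulfide (3-oxo; 5β-H; 8α-OH; 8β-CH3; 9β-CH2SPh; 10β-CH3), via keto acid 14 (not isolated)
Conditions: PhSNa, DMF, 110 °C; aq HCl; then K2CO3, MeOH, rt
Reagents that add atoms: sodium benzenethiolate, [Na+].[S-]c1ccccc1
Why: Krapcho-type dealkoxycarbonylation: thiolate opens the lactone by SN2 attack at C11 (alkyl–oxygen cleavage), the β-keto carboxylate loses CO2, and the former quaternary C5 becomes a base-labile methine that should settle in the cis-fused ketone (C5–H syn to the C10 methyl), the stable fusion of a hydrindan-1-one with an angular methyl and the only one that avoids the syn-axial 8-CH3/10-CH3 contact.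

Step 12
Reactants: 15 cis-hydrindanone sulfide
Product: 16 cis-hydrindanone sulfone (9β-CH2SO2Ph)
Conditions: (NH4)6Mo7O24·4H2O (10 mol %), 30% H2O2, EtOH, 0 °C → rt
Reagents that add atoms: hydrogen peroxide, OO
Why: Molybdate-catalysed peroxide oxidation of sulfide to sulfone installs the carbanion-stabilising group for the chain coupling before the oxidising conditions of step 14, which a sulfide would not survive; ketone and tertiary alcohol are inert.

Step 13
Reactants: 16 cis-hydrindanone sulfone
Product: 17 3-isopropenyl tertiary alcohol (1-isopropenylcyclopentanol unit at C3)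
Conditions: CH2=C(CH3)MgBr (excess), CeCl3, THF, −78 °C → 0 °C; aq NH4Cl
Reagents that add atoms: isopropenylmagnesium bromide, CC(=C)[Mg]Br
Why: Cerium-mediated Grignard addition (suppressing enolisation of the hindered ketone) places on C3 the three carbons that become C4 and its two methyl groups; either configuration of the new carbinol serves because C3 returns to a carbonyl in step 14.

Step 14
Reactants: 17 3-isopropenyl tertiary alcohol
Product: 18 cis-decalin-3-one sulfone (4,4-dimethyl; 5β-H; 8α-OH; 8β-CH3; 9β-CH2SO2Ph; 10β-CH3)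
Conditions: [N,N′-bis(3,5-di-tert-butylsalicylidene)-1,2-cyclohexanediaminato]cobalt (divalent cobalt, 5 mol %), N-fluoro-2,4,6-trimethylpyridinium triflate, PhSiH3, acetone, 0 °C → rt
Reagents that add atoms: none
Why: A cobalt hydride formed from the cobalt salen complex, the N-fluoropyridinium oxidant and PhSiH3 transfers a hydrogen atom to the CH2 terminus of the isopropenyl group (Markovnikov), the tertiary C4 radical is captured by cobalt and oxidised to a cationic alkylcobalt species, and the C3–C5 bond then migrates to C4 with loss of cobalt while the hydroxyl becomes the C3 carbonyl. The closest known reaction type is the cobalt-salen hydrogen-atom-transfer/radical–polar crossover semipinacol rearrangement of tertiary allylic alcohols, whose polar counterpart is the acid-induced pinacol-type enlargement of 1-alkenylcycloalkanols. No ring is closed: the five-membered ring (C3, C2, C1, C10, C5) becomes six-membered ring A by a suprafacial 1,2-alkyl shift that inserts C4 between C3 and C5 and at the same time creates the C4 quaternary centre with both methyl groups. No new stereocentre is formed: C5 migrates with retention, so the cis ring fusion set in step 11 is carried unchanged into the decalin, where it can no longer epimerise, and the C3 carbinol centre is erased. The step needs migration of C5 in preference to the C2 methylene and to oxirane closure by the hydroxyl; C5 is the more substituted, more electron-rich carbon, and a salen ligand of low donor strength is chosen to favour the shift. The sulfone, the tertiary C8 hydroxyl and all C–H bonds should be inert because the hydride reacts only with the alkene.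

Step 15
Reactants: 18 cis-decalin-3-one sulfone
Product: 19 3β,8α-diol sulfone ((3S)-alcohol)
Conditions: (R)-2-methyl-CBS-oxazaborolidine (0.5 equiv), BH3·SMe2, THF, −20 °C; MeOH
Reagents that add atoms: none
Why: Corey–Bakshi–Shibata reduction: the oxazaborolidine distinguishes the quaternary C4 (large) from the C2 methylene (small), and the (R)-catalyst should deliver hydride to the face that gives the (3S)-alcohol (hydroxyl β, cis to C5–H and the C10 methyl) by reagent control, independent of the conformation of the flexible cis-decalin.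

Step 16
Reactants: 19 3β,8α-diol sulfone
Product: 20 3,8-bis(triethylsilyl) ether sulfone
Conditions: TESOTf, 2,6-lutidine, CH2Cl2, −78 °C → 0 °C
Reagents that add atoms: triethylsilyl triflate, CC[Si](CC)(CC)OS(=O)(=O)C(F)(F)F
Why: Silylation with the silyl triflate protects the secondary and the hindered tertiary hydroxyl, so that only the α-sulfonyl position is deprotonated in step 22.

Step 17
Reactants: 21 (2E,6E)-farnesol
Product: 22 (2E,6E)-farnesyl acetate
Conditions: Ac2O, pyridine, DMAP (cat.), CH2Cl2, rt
Reagents that add atoms: acetic anhydride, CC(=O)OC(C)=O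
Why: Acetylation protects the allylic alcohol for the allylic oxidation.

Step 18
Reactants: 22 (2E,6E)-farnesyl acetate
Product: 23 (2E,6E,10E)-12-hydroxy-3,7,11-trimethyldodeca-2,6,10-trien-1-yl acetate
Conditions: SeO2 (0.3 equiv), t-BuOOH, salicylic acid (0.1 equiv), CH2Cl2, 0 °C → rt
Reagents that add atoms: tert-butyl hydroperoxide, CC(C)(C)OO
Why: Selenium dioxide-catalysed allylic oxidation (Riley oxidation: ene reaction then [2,3]-sigmatropic shift) attacks the terminal, most electron-rich trisubstituted alkene at its E-methyl group and should give the E-allylic alcohol.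

Step 19
Reactants: 23 12-hydroxyfarnesyl acetate
Product: 24 (2E,6E,10E)-12-[(tert-butyldimethylsilyl)oxy]-3,7,11-trimethyldodeca-2,6,10-trien-1-yl acetate
Conditions: TBSCl, imidazole, DMF, rt
Reagents that add atoms: tert-butyldimethylsilyl chloride, CC(C)(C)[Si](C)(C)Cl
Why: Silylation of the primary allylic alcohol protects the future terminal hydroxyl of the target through the coupling.

Step 20
Reactants: 24 silyl ether acetate
Product: 25 (2E,6E,10E)-12-[(tert-butyldimethylsilyl)oxy]-3,7,11-trimethyldodeca-2,6,10-trien-1-ol
Conditions: K2CO3, MeOH, rt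
Reagents that add atoms: none
Why: Base-catalysed methanolysis (transesterification) removes the acetate while the silyl ether stays.

Step 21
Reactants: 25 silyl ether alcohol
Product: 26 (2E,6E,10E)-1-bromo-12-[(tert-butyldimethylsilyl)oxy]-3,7,11-trimethyldodeca-2,6,10-triene
Conditions: CBr4, PPh3, CH2Cl2, 0 °C
Reagents that add atoms: carbon tetrabromide, BrC(Br)(Br)Br
Why: The Appel reaction converts the primary allylic alcohol into the allylic bromide at low temperature without allylic transposition or loss of alkene geometry.

Step 22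
Reactants: 20 3,8-bis(triethylsilyl) ether sulfone; 26 allylic bromide
Product: 28 coupled C11 phenylsulfonyl triene tris(silyl ether), via lithiated sulfone 27 (not isolated)
Conditions: n-BuLi, THF–HMPA, −78 °C; then 26, −78 °C → −20 °C
Reagents that add atoms: none
Why: Alkylation of an α-sulfonyl carbanion with a primary allylic bromide (SN2) forms the C11–C12 bond and leaves the three E-alkenes untouched; the new C11 centre is removed in step 23.

Step 23
Reactants: 28 coupled C11 phenylsulfonyl triene
Product: 29 desulfonylated tris(silyl ether) of the target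
Conditions: Na/Hg (6% Na), Na2HPO4, MeOH–THF, −20 °C
Reagents that add atoms: none
Why: Reductive desulfonylation with sodium amalgam (electron-transfer cleavage of the C–S bond, protonation by methanol); the sulfone is homoallylic and has no β-leaving group, so neither alkene migration nor Julia-type elimination is expected.

Step 24
Reactants: 29 desulfonylated tris(silyl ether)
Product: 30 target as given ((3S,5S,8R,9R,10S), 13E,17E,21E)
Conditions: TBAF, THF, rt → 40 °C; aq NH4Cl
Reagents that add atoms: none
Why: Fluoride-mediated desilylation cleaves the two triethylsilyl ethers and the allylic tert-butyldimethylsilyl ether and should give the triol without touching alkenes or stereocentres.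

**Compound list**

1 | 3-methylcyclopent-2-en-1-one | CC1=CC(=O)CC1 | starting material
2 | 2-iodo-3-methylcyclopent-2-en-1-one | CC1=C(I)C(=O)CC1 | intermediate
3 | methyl 2-methyl-5-oxocyclopent-1-ene-1-carboxylate | COC(=O)C1=C(C)CCC1=O | intermediate
4 | 3-[(tert-butyldimethylsilyl)oxy]propanal | O=CCCO[Si](C)(C)C(C)(C)C | starting material
5 | racemic 5-[(tert-butyldimethylsilyl)oxy]pent-1-en-3-ol | C=CC(O)CCO[Si](C)(C)C(C)(C)C | intermediate
6 | 5-[(tert-butyldimethylsilyl)oxy]pent-1-en-3-one | C=CC(=O)CCO[Si](C)(C)C(C)(C)C | intermediate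
7 | (3Z)-3,5-bis[(tert-butyldimethylsilyl)oxy]penta-1,3-diene | C=C/C(O[Si](C)(C)C(C)(C)C)=C/CO[Si](C)(C)C(C)(C)C | intermediate
8 | cis-fused Diels–Alder adduct: 3-oxo, 5β-CO2Me, 10β-CH3, 9β-CH2OTBS, C7=C8 enol ether with 8-OTBS | CC(C)(C)[Si](C)(C)OC[C@@H]1[C@@]2(C)CCC(=O)[C@@]2(C(=O)OC)CC=C1O[Si](C)(C)C(C)(C)C | intermediate
9 | 3α-alcohol of 8 | CC(C)(C)[Si](C)(C)OC[C@@H]1[C@@]2(C)CC[C@@H](O)[C@@]2(C(=O)OC)CC=C1O[Si](C)(C)C(C)(C)C | intermediate
10 | hydroxy keto ester: 3α,11-dihydroxy-8-oxo, 5β-CO2Me, C9 epimers | OCC1[C@@]2(C)CC[C@@H](O)[C@@]2(C(=O)OC)CCC1=O | intermediate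
11 | bridged δ-lactone (C11–O–CO–C5), 8-oxo, 3α-hydroxy, 10β-CH3 | O1C[C@@H]2[C@@]3(C)CC[C@@H](O)[C@@]3(C1=O)CCC2=O | intermediate
12 | lactone diol: 8α-hydroxy-8β-methyl, 3α-hydroxy | O1C[C@@H]2[C@@]3(C)CC[C@@H](O)[C@@]3(C1=O)CC[C@@]2(C)O | intermediate
13 | β-keto lactone: 3-oxo, 8α-hydroxy-8β-methyl | O1C[C@@H]2[C@@]3(C)CCC(=O)[C@@]3(C1=O)CC[C@@]2(C)O | intermediate
14 | keto acid: 3-oxo, 5β-CO2H, 9β-CH2SPh, 8α-hydroxy-8β-methyl | c1ccccc1SC[C@@H]1[C@@]2(C)CCC(=O)[C@@]2(C(=O)O)CC[C@@]1(C)O | intermediate
15 | cis-hydrindanone sulfide: 3-oxo, 5β-H, 8α-OH, 8β-CH3, 9β-CH2SPh, 10β-CH3 | c1ccccc1SC[C@@H]1[C@@]2(C)CCC(=O)[C@H]2CC[C@@]1(C)O | intermediate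
16 | cis-hydrindanone sulfone (9β-CH2SO2Ph) | O=S(=O)(c1ccccc1)C[C@@H]1[C@@]2(C)CCC(=O)[C@H]2CC[C@@]1(C)O | intermediate
17 | 3-isopropenyl tertiary alcohol (3α-OH drawn), 5β-H | O=S(=O)(c1ccccc1)C[C@@H]1[C@@]2(C)CC[C@](O)(C(C)=C)[C@H]2CC[C@@]1(C)O | intermediate
18 | cis-decalin-3-one sulfone: 4,4-dimethyl, 5β-H, 8α-OH, 8β-CH3, 9β-CH2SO2Ph, 10β-CH3 | O=S(=O)(c1ccccc1)C[C@@H]1[C@@]2(C)CCC(=O)C(C)(C)[C@H]2CC[C@@]1(C)O | intermediate
19 | 3β,8α-diol sulfone (3S) | O=S(=O)(c1ccccc1)C[C@@H]1[C@@]2(C)CC[C@H](O)C(C)(C)[C@H]2CC[C@@]1(C)O | intermediate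
20 | 3,8-bis(triethylsilyl) ether sulfone | O=S(=O)(c1ccccc1)C[C@@H]1[C@@]2(C)CC[C@H](O[Si](CC)(CC)CC)C(C)(C)[C@H]2CC[C@@]1(C)O[Si](CC)(CC)CC | intermediate
21 | (2E,6E)-farnesol | CC(C)=CCC/C(C)=C/CC/C(C)=C/CO | starting material
22 | (2E,6E)-farnesyl acetate | CC(C)=CCC/C(C)=C/CC/C(C)=C/COC(C)=O | intermediate
23 | (2E,6E,10E)-12-hydroxy-3,7,11-trimethyldodeca-2,6,10-trien-1-yl acetate | OC/C(C)=C/CC/C(C)=C/CC/C(C)=C/COC(C)=O | intermediate
24 | (2E,6E,10E)-12-[(tert-butyldimethylsilyl)oxy]-3,7,11-trimethyldodeca-2,6,10-trien-1-yl acetate | CC(C)(C)[Si](C)(C)OC/C(C)=C/CC/C(C)=C/CC/C(C)=C/COC(C)=O | intermediate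
25 | (2E,6E,10E)-12-[(tert-butyldimethylsilyl)oxy]-3,7,11-trimethyldodeca-2,6,10-trien-1-ol | CC(C)(C)[Si](C)(C)OC/C(C)=C/CC/C(C)=C/CC/C(C)=C/CO | intermediate
26 | (2E,6E,10E)-1-bromo-12-[(tert-butyldimethylsilyl)oxy]-3,7,11-trimethyldodeca-2,6,10-triene | CC(C)(C)[Si](C)(C)OC/C(C)=C/CC/C(C)=C/CC/C(C)=C/CBr | intermediate
27 | C11-lithiated sulfone of 20 | [Li]C(S(=O)(=O)c1ccccc1)[C@@H]1[C@@]2(C)CC[C@H](O[Si](CC)(CC)CC)C(C)(C)[C@H]2CC[C@@]1(C)O[Si](CC)(CC)CC | intermediate
28 | coupled C11 phenylsulfonyl triene tris(silyl ether), C11 epimers | C/C(=C\CC/C(C)=C/CC/C(C)=C/CC(S(=O)(=O)c1ccccc1)[C@@H]1[C@@]2(C)CC[C@H](O[Si](CC)(CC)CC)C(C)(C)[C@H]2CC[C@@]1(C)O[Si](CC)(CC)CC)CO[Si](C)(C)C(C)(C)C | intermediate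
29 | desulfonylated tris(silyl ether) of the target | C/C(=C\CC/C(C)=C/CC/C(C)=C/CC[C@@H]1[C@@]2(C)CC[C@H](O[Si](CC)(CC)CC)C(C)(C)[C@H]2CC[C@@]1(C)O[Si](CC)(CC)CC)CO[Si](C)(C)C(C)(C)C | intermediate
30 | target as given: 3β,8α-dihydroxy, 5β-H, 8β-CH3, 9β side chain, 10β-CH3, 13E,17E,21E, terminal E-allylic alcohol | C/C(=C\CC/C(C)=C/CC/C(C)=C/CC[C@@H]1[C@@]2(C)CC[C@H](O)C(C)(C)[C@H]2CC[C@@]1(C)O)CO | target

**Step count and risks**

Total step count: 24. Longest linear sequence: 17 steps (from 4: steps 3–16 and 22–24).

Steps most likely to fail: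

1. Step 14. The cationic intermediate may be captured by the neighbouring hydroxyl (oxirane closure), or the C2 methylene may migrate in competition with C5. Fallback, setting out from 16 and returning at 18, by the polar selenium-based one-carbon ring enlargement: acetone and benzeneselenol (ZnCl2) give 2,2-bis(phenylseleno)propane F1. n-BuLi cleaves one C–Se bond, and the resulting 2-lithio-2-(phenylseleno)propane (in excess, because the hydroxyl and the α-sulfonyl position are deprotonated first) adds to the C3 ketone of 16 to give the β-hydroxy selenide F2. AgBF4 on alumina in CH2Cl2 then removes selenium from the exocyclic carbon while the more substituted C5 migrates, which leads to 18.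

2. Step 6. The β,β-disubstituted dienophile may react too slowly along the catalyst-bound pathway and with poor facial discrimination, so that an achiral background reaction erodes the enantiomeric purity at C10. Fallback, setting out from 2 and returning at 11, with facial control from a covalently bound auxiliary: carbonylation of 2 (PdCl2(PPh3)2, CO, Et3N) in the presence of (+)-8-phenylmenthol gives the 8-phenylmenthyl ester F3. Cycloaddition with 7 promoted by EtAlCl2 at −78 °C, where the aryl group covers one face of the chelated dienophile, gives the auxiliary adduct F4. NaBH4 gives the C3 alcohol F5, and TBAF as in step 8 closes the lactone with expulsion of 8-phenylmenthol, which leads to 11.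

3. Step 11. SN2 displacement at the hindered C11 methylene may be slow, which lets attack of the thiolate at the carbonyl groups (retro-Claisen ring opening) compete. Fallback, setting out from 13 and returning at 15, by acyl–oxygen instead of alkyl–oxygen cleavage: LiOH in THF–H2O at 0 °C opens the lactone, and acidification with gentle warming decarboxylates the β-keto acid to the hydroxy ketone F6, which is equilibrated to the cis fusion with K2CO3 in MeOH. PhSSPh/PBu3 then converts the primary C11 hydroxyl through its oxyphosphonium salt into the phenyl sulfide 15.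

**Further compounds**

F1 | step 14 | 2,2-bis(phenylseleno)propane | CC(C)([Se]c1ccccc1)[Se]c1ccccc1
F2 | step 14 | β-hydroxy selenide: 3-hydroxy-3-[2-(phenylseleno)propan-2-yl] derivative of 16 (C3 epimers) | O=S(=O)(c1ccccc1)C[C@@H]1[C@@]2(C)CCC(O)(C(C)(C)[Se]c3ccccc3)[C@H]2CC[C@@]1(C)O
F3 | step 6 | (1S,2R,5S)-8-phenylmenthyl 2-methyl-5-oxocyclopent-1-ene-1-carboxylate | C[C@H]1CC[C@@H]([C@H](C1)OC(=O)C2=C(C)CCC2=O)C(C)(C)c3ccccc3
F4 | step 6 | 8-phenylmenthyl ester analogue of adduct 8 | CC(C)(C)[Si](C)(C)OC[C@@H]1[C@@]2(C)CCC(=O)[C@@]2(C(=O)O[C@H]3C[C@@H](C)CC[C@@H]3C(C)(C)c4ccccc4)CC=C1O[Si](C)(C)C(C)(C)C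
F5 | step 6 | 8-phenylmenthyl ester analogue of alcohol 9 | CC(C)(C)[Si](C)(C)OC[C@@H]1[C@@]2(C)CC[C@@H](O)[C@@]2(C(=O)O[C@H]3C[C@@H](C)CC[C@@H]3C(C)(C)c4ccccc4)CC=C1O[Si](C)(C)C(C)(C)C
F6 | step 11 | hydroxy ketone: 3-oxo, 5β-H, 8α-OH, 8β-CH3, 9β-CH2OH, 10β-CH3 | OC[C@@H]1[C@@]2(C)CCC(=O)[C@H]2CC[C@@]1(C)O
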